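The plan cuts the C1–C2 bond of ring A together with the C9–C10 bond of ring B. An open-chain iodide that holds only the C5 and C13 stereocentres is closed in one radical cascade: the C2 radical attacks C1, the CH2 end of the isopropenyl group on C5 (ring A), the tertiary C10 radical attacks C9 of an allylic sulfone (ring B), and loss of the sulfonyl radical places the C7=C8 bond next to the C6 ketone. The step exploits the quaternary C10 between C1 and C9 and the oxygen on C6. The precursor is joined from an (R)-linalool-derived allyl sulfone and a lactone from an enantioselective ester-enolate Claisen rearrangement.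

Key step: step 8

Assumption (chemistry): the (S,S)-enantiomer of the boron controller is taken to give the (2R)-acid 8 in step 4; if the sense of induction is the opposite one, the (R,R)-controller is used and nothing else changes. Labdane numbering (C1–C20) is used for the atoms of all intermediates.

Step 1
Reactants: 1 (R)-linalool
Product: 2 (2E,6R)-2,6-dimethylocta-2,7-diene-1,6-diol
Conditions: SeO2 (0.3 equiv), t-BuOOH (3 equiv), salicylic acid (cat.), CH2Cl2, rt
Reagents that add atoms: tert-butyl hydroperoxide CC(C)(C)OO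
Why: Riley allylic oxidation (ene reaction, then [2,3]-sigmatropic shift) is selective for the (E)-methyl group of the trisubstituted alkene (the future C7); the vinyl group has no allylic hydrogen and the C13 carbinol centre is not touched.

Step 2
Reactants: 2 (2E,6R)-2,6-dimethylocta-2,7-diene-1,6-diol
Product: 4 (3R,6E)-3,7-dimethyl-8-(phenylsulfonyl)octa-1,6-dien-3-ol, via mesylate 3 (not isolated)
Conditions: MsCl, Et3N, CH2Cl2, −40 °C; then PhSO2Na, Bu4NI (cat.), DMF, rt
Reagents that add atoms: sodium benzenesulfinate [Na+].[O-]S(=O)c1ccccc1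
Why: Only the primary allylic alcohol is sulfonylated, and SN2 S-alkylation of the sulfinate should give the allyl sulfone with the (E) geometry retained.

Step 3
Reactants: 5 3-methylbut-2-en-1-ol (prenol); 6 3-methylbut-3-enoic acid
Product: 7 3-methylbut-2-en-1-yl 3-methylbut-3-enoate
Conditions: DCC, DMAP (cat.), CH2Cl2, 0 °C
Reagents that add atoms: none
Why: Steglich esterification at low temperature should give the ester without moving the β,γ-double bond into conjugation.

Step 4
Reactants: 7 3-methylbut-2-en-1-yl 3-methylbut-3-enoate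
Product: 8 (2R)-3,3-dimethyl-2-(prop-1-en-2-yl)pent-4-enoic acid
Conditions: (S,S)-[TsNCH(Ph)CH(Ph)NTs]BBr (1.2 equiv, from the bis-sulfonamide and BBr3), Et3N, toluene/hexane, −78 °C → 4 °C; aqueous work-up
Reagents that add atoms: none
Why: Soft enolisation by the chiral boron bromide and Ireland–Claisen ([3,3]-sigmatropic) rearrangement through a chair transition state form the crowded C4–C5 bond; the C2-symmetric bis-sulfonamide on boron selects the enolate face and so sets C5, the only new stereocentre because the allyl terminus carries two methyl groups.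

Step 5
Reactants: 8 (2R)-3,3-dimethyl-2-(prop-1-en-2-yl)pent-4-enoic acid
Product: 10 (3R)-4,4-dimethyl-3-(prop-1-en-2-yl)oxan-2-one, via hydroxy acid 9 (not isolated)
Conditions: catecholborane (3 equiv), RhCl(PPh3)3 (3 mol %), THF, rt; NaOH, H2O2, 0 °C; then aq. HCl (pH 2), rt
Reagents that add atoms: hydrogen peroxide OO
Why: Rhodium-catalysed hydroboration takes the monosubstituted vinyl group much faster than the hindered 1,1-disubstituted isopropenyl group, oxidation gives the anti-Markovnikov C2 alcohol and acid closes the δ-lactone without touching C5.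

Step 6
Reactants: 4 (3R,6E)-3,7-dimethyl-8-(phenylsulfonyl)octa-1,6-dien-3-ol; 10 (3R)-4,4-dimethyl-3-(prop-1-en-2-yl)oxan-2-one
Product: 11 (4R,7E,11R)-1,11-dihydroxy-3,3,7,11-tetramethyl-6-(phenylsulfonyl)-4-(prop-1-en-2-yl)trideca-7,12-dien-5-one (mixture at the sulfone-bearing carbon)
Conditions: 4 (2.1 equiv), n-BuLi (4.2 equiv), THF, −78 °C; then 10, −78 → −30 °C; aq. NH4Cl
Reagents that add atoms: none
Why: Claisen-type C-acylation of the α-sulfonyl allyl carbanion at its α-carbon by the lactone forms the C6–C7 bond and frees the C2 hydroxyl; the second equivalent of carbanion deprotonates the β-keto sulfone and drives the addition, and the stabilised carbanion should be too weak a base to enolise the lactone at C5.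

Step 7
Reactants: 11 (4R,7E,11R)-1,11-dihydroxy-3,3,7,11-tetramethyl-6-(phenylsulfonyl)-4-(prop-1-en-2-yl)trideca-7,12-dien-5-one
Product: 12 (4R,7E,11R)-11-hydroxy-1-iodo-3,3,7,11-tetramethyl-6-(phenylsulfonyl)-4-(prop-1-en-2-yl)trideca-7,12-dien-5-one
Conditions: PPh3, N-iodosuccinimide, CH2Cl2, −20 °C
Reagents that add atoms: N-iodosuccinimide O=C1CCC(=O)N1I
Why: Appel-type iodination under neutral conditions converts only the unhindered primary alcohol; the tertiary allylic alcohol does not react and the acidic β-keto sulfone is not deprotonated.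

Step 8
Reactants: 12 (4R,7E,11R)-11-hydroxy-1-iodo-3,3,7,11-tetramethyl-6-(phenylsulfonyl)-4-(prop-1-en-2-yl)trideca-7,12-dien-5-one
Product: 13 (5S,9S,10R,13R)-13-hydroxylabda-7,14-dien-6-one
Conditions: Bu3SnH (1.1 equiv) and AIBN (0.2 equiv) by syringe pump (8 h), benzene (5 mM), 80 °C
Reagents that add atoms: none
Why: Bu3Sn• abstracts iodine to give the primary C2 radical, which adds to C1, the CH2 terminus of the isopropenyl group on C5, and forms the C1–C2 bond; the tertiary C10 radical then adds to C9 of the allylic sulfone and the C8 radical expels PhSO2•, which carries the chain with Bu3SnH and leaves the C7=C8 bond conjugated with the C6 ketone. The closest known reaction types are tin-mediated 6-endo radical polyene cyclisations and radical addition–fragmentation on allylic sulfones. Ring A closes 6-endo-trig onto the 1,1-disubstituted alkene, and ring B closes 6-endo-trig with β-elimination of the sulfonyl radical. C10 is set by a chair–chair transition state in which the chain on the existing C5 stereocentre is equatorial, so that the new C10–C9 bond is equatorial and the C10 methyl axial (trans ring fusion); C9 is set by the (E) geometry of the C8=C9 alkene, which puts the side chain equatorial. The step needs 6-endo instead of 5-exo closure of the first ring and a single position for the new double bond: the former is favoured by the methyl group on the internal alkene carbon C10 and by the crowded neighbours C5 and C4, which hinder attack at C10, and the latter is fixed by the sulfonyl leaving group on C7.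

Step 9
Reactants: 13 (5S,9S,10R,13R)-13-hydroxylabda-7,14-dien-6-one
Product: 14 (5S,6R,9S,10R,13R)-labda-7,14-diene-6,13-diol (6β-hydroxyl)
Conditions: NaBH4, CeCl3·7H2O, MeOH, −78 → 0 °C
Reagents that add atoms: none
Why: Luche reduction gives 1,2-reduction of the enone; hydride should attack C6 from the α face, away from the axial methyl groups on C10 and C4, and give the axial 6β-alcohol.

Step 10
Reactants: 14 (5S,6R,9S,10R,13R)-labda-7,14-diene-6,13-diol; 15 butanoic acid
Product: 16 (5S,6S,9S,10R,13R)-13-hydroxylabda-7,14-dien-6-yl butanoate (CNP0339102.1)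
Conditions: PPh3, DIAD, toluene, 0 °C → rt
Reagents that add atoms: none
Why: Mitsunobu esterification replaces the activated 6β-oxygen by butanoate with inversion (SN2 at the allylic C6 from the open α face) and so sets the 6α ester; the tertiary C13 alcohol does not react.

Compound list
1 | (R)-linalool, (3R)-3,7-dimethylocta-1,6-dien-3-ol | C=C[C@](C)(O)CCC=C(C)C | starting material
2 | (2E,6R)-2,6-dimethylocta-2,7-diene-1,6-diol | C=C[C@](C)(O)CC/C=C(C)/CO | intermediate
3 | (2E,6R)-6-hydroxy-2,6-dimethylocta-2,7-dien-1-yl methanesulfonate | C=C[C@](C)(O)CC/C=C(C)/COS(C)(=O)=O | intermediate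
4 | (3R,6E)-3,7-dimethyl-8-(phenylsulfonyl)octa-1,6-dien-3-ol | C=C[C@](C)(O)CC/C=C(C)/CS(=O)(=O)c1ccccc1 | intermediate
5 | 3-methylbut-2-en-1-ol (prenol) | CC(C)=CCO | starting material
6 | 3-methylbut-3-enoic acid | C=C(C)CC(=O)O | starting material
7 | 3-methylbut-2-en-1-yl 3-methylbut-3-enoate | C=C(C)CC(=O)OCC=C(C)C | intermediate
8 | (2R)-3,3-dimethyl-2-(prop-1-en-2-yl)pent-4-enoic acid | C=CC(C)(C)[C@@H](C(C)=C)C(=O)O | intermediate
9 | (2R)-5-hydroxy-3,3-dimethyl-2-(prop-1-en-2-yl)pentanoic acid | OCCC(C)(C)[C@@H](C(C)=C)C(=O)O | intermediate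
10 | (3R)-4,4-dimethyl-3-(prop-1-en-2-yl)oxan-2-one | O=C1OCCC(C)(C)[C@H]1C(C)=C | intermediate
11 | (4R,7E,11R)-1,11-dihydroxy-3,3,7,11-tetramethyl-6-(phenylsulfonyl)-4-(prop-1-en-2-yl)trideca-7,12-dien-5-one | C=C[C@](C)(O)CC/C=C(C)/C(S(=O)(=O)c1ccccc1)C(=O)[C@H](C(C)=C)C(C)(C)CCO | intermediate
12 | (4R,7E,11R)-11-hydroxy-1-iodo-3,3,7,11-tetramethyl-6-(phenylsulfonyl)-4-(prop-1-en-2-yl)trideca-7,12-dien-5-one | C=C[C@](C)(O)CC/C=C(C)/C(S(=O)(=O)c1ccccc1)C(=O)[C@H](C(C)=C)C(C)(C)CCI | intermediate
13 | (5S,9S,10R,13R)-13-hydroxylabda-7,14-dien-6-one | C=C[C@](C)(O)CC[C@H]1C(C)=CC(=O)[C@H]2C(C)(C)CCC[C@]12C | intermediate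
14 | (5S,6R,9S,10R,13R)-labda-7,14-diene-6,13-diol | C=C[C@](C)(O)CC[C@H]1C(C)=C[C@@H](O)[C@H]2C(C)(C)CCC[C@]12C | intermediate
15 | butanoic acid | CCCC(=O)O | starting material
16 | (5S,6S,9S,10R,13R)-13-hydroxylabda-7,14-dien-6-yl butanoate | C=C[C@](C)(O)CC[C@H]1C(C)=C[C@H](OC(=O)CCC)[C@H]2C(C)(C)CCC[C@]12C | target

Total step count: 10. Longest linear sequence: 8 steps (steps 3 to 10, from 5 and 6); the sulfone branch has 2 steps.

Steps most likely to fail

Step 8. What may go wrong is 5-exo attack of the C2 radical at C10 in competition with the 6-endo closure, and reduction of the open-chain radicals before they cyclise. The fallback replaces the alkyl radical by an acyl radical, for which 6-endo closure onto 1,1-disubstituted alkenes is the normal course. It sets out from 11. Dess–Martin oxidation of the primary alcohol should give the aldehyde (4R,7E,11R)-11-hydroxy-3,3,7,11-tetramethyl-5-oxo-6-(phenylsulfonyl)-4-(prop-1-en-2-yl)trideca-7,12-dienal F1. Thiol-catalysed hydrogen abstraction from the aldehyde (tert-dodecanethiol, AIBN, benzene, 80 °C) starts the same two ring closures and sulfonyl loss and should give the diketone (5S,9S,10R,13R)-13-hydroxylabda-7,14-diene-2,6-dione F2. The unhindered C2 ketone is converted into the tosylhydrazone of F2 at C2 F3 (TsNHNH2, EtOH, rt), and reduction with catecholborane followed by NaOAc comes back to the route at 13.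

Step 10. What may go wrong is elimination of the activated axial 6β-oxygen with the anti-periplanar hydrogen on C5, or slow substitution at the hindered centre; poor facial selectivity in step 9 would show at the same place. The fallback sets C6 by thermodynamic control instead of inversion. It sets out from 13. Meerwein–Ponndorf–Verley reduction under equilibrating conditions (Al(O-i-Pr)3, i-PrOH, toluene, reflux, acetone kept in the flask) should give the equatorial alcohol (5S,6S,9S,10R,13R)-labda-7,14-diene-6,13-diol F4. Acylation of its secondary hydroxyl with butanoic anhydride, Et3N and DMAP comes back to the route at 16.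

Step 6. What may go wrong is proton transfer from the enolisable lactone to the carbanion, reversal of the acylation, and loss of configuration at C5. The fallback replaces acylation by addition at the aldehyde oxidation level. It sets out from 10. Reduction with i-Bu2AlH (CH2Cl2, −78 °C) should give the lactol (3R)-4,4-dimethyl-3-(prop-1-en-2-yl)oxan-2-ol F5. The dilithio derivative of 4 adds to its open hydroxy aldehyde form to give (4R,7E,11R)-3,3,7,11-tetramethyl-6-(phenylsulfonyl)-4-(prop-1-en-2-yl)trideca-7,12-diene-1,5,11-triol F6. Selective iodination of the primary hydroxyl (PPh3, N-iodosuccinimide) gives (4R,7E,11R)-1-iodo-3,3,7,11-tetramethyl-6-(phenylsulfonyl)-4-(prop-1-en-2-yl)trideca-7,12-diene-5,11-diol F7, and Dess–Martin oxidation of the secondary alcohol comes back to the route at 12.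

Further compounds
F1 | step 8 | (4R,7E,11R)-11-hydroxy-3,3,7,11-tetramethyl-5-oxo-6-(phenylsulfonyl)-4-(prop-1-en-2-yl)trideca-7,12-dienal | C=C[C@](C)(O)CC/C=C(C)/C(S(=O)(=O)c1ccccc1)C(=O)[C@H](C(C)=C)C(C)(C)CC=O
F2 | step 8 | (5S,9S,10R,13R)-13-hydroxylabda-7,14-diene-2,6-dione | C=C[C@](C)(O)CC[C@H]1C(C)=CC(=O)[C@H]2C(C)(C)CC(=O)C[C@]12C
F3 | step 8 | tosylhydrazone of F2 at C2 | C=C[C@](C)(O)CC[C@H]1C(C)=CC(=O)[C@H]2C(C)(C)CC(=NNS(=O)(=O)c3ccc(C)cc3)C[C@]12C
F4 | step 10 | (5S,6S,9S,10R,13R)-labda-7,14-diene-6,13-diol | C=C[C@](C)(O)CC[C@H]1C(C)=C[C@H](O)[C@H]2C(C)(C)CCC[C@]12C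
F5 | step 6 | (3R)-4,4-dimethyl-3-(prop-1-en-2-yl)oxan-2-ol | OC1OCCC(C)(C)[C@H]1C(C)=C
F6 | step 6 | (4R,7E,11R)-3,3,7,11-tetramethyl-6-(phenylsulfonyl)-4-(prop-1-en-2-yl)trideca-7,12-diene-1,5,11-triol | C=C[C@](C)(O)CC/C=C(C)/C(S(=O)(=O)c1ccccc1)C(O)[C@H](C(C)=C)C(C)(C)CCO
F7 | step 6 | (4R,7E,11R)-1-iodo-3,3,7,11-tetramethyl-6-(phenylsulfonyl)-4-(prop-1-en-2-yl)trideca-7,12-diene-5,11-diol | C=C[C@](C)(O)CC/C=C(C)/C(S(=O)(=O)c1ccccc1)C(O)[C@H](C(C)=C)C(C)(C)CCI
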